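## Analysis of the target

Target 15 is a benzyl-type depside: two benzene rings joined through a CH2–O–C(=O) bridge. Ring B is a methyl benzoate with C1 CO2Me, C2 OH, C3 CH3, C4 OH, C5 H and C6 CH2O. Ring A is the acyl part, with C1' bearing the ester carbonyl, C2' OH, C3' CHO, C4' OH, C5' H and C6' CH3. There is no ring fusion and no stereocentre, so the difficulty lies in regiochemistry and functional-group tolerance. The sensitive groups are the salicylaldehyde of ring A, the four phenols and, above all, the benzylic oxygen on the C6 arm, which sits ortho to the C1 methyl ester. If that oxygen is ever a free alcohol or alkoxide it closes onto C1 to a five-membered lactone, and the benzylic C–O bond is also open to hydrogenolysis. Ring B carries five contiguous substituents (C6, C1, C2, C3, C4), which is hard to reach by substitution of a simpler arene, and on ring A the formyl group must go between the two oxygens and not to C5'. The strategy rests on the sequence C1(CO2Me)–C2(O)–C3(CH3)–C4(O) of ring B. This is the oxidation pattern of a 3-methyl-2,4-dioxocyclohexane-1-carboxylate, which is the sum of a malonate (C1, C2) and an ethyl enone (C3 to C6), so ring B can be assembled from sp3 carbons with the ring A ester already on the C6 arm and made aromatic afterwards.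

## Retrosynthetic reasoning

15 to 14. The last operation is kept free of bond construction. In 14 the C3' aldehyde is a dimethyl acetal and the C2' and C4' phenols are methoxymethyl ethers. All three are acetals that fall to dilute aqueous acid, which both 2,6-disubstituted aryl esters tolerate; base or hydrogenolysis would endanger the C6 CH2–O bond.

14 to 13. Ring B of 14 is taken back by two hydrogens to the enolised dione 13. The forward reaction is a dehydrogenation that must spare the acetal and the electron-rich ring A. What is gained is that every substituent of ring B can be placed by carbonyl chemistry on sp3 carbons.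

13 to 10 and 11. The bonds C1–C6 and C2–C3 are cut. C1–C6 lies beta to the C4 carbonyl (conjugate-addition retron) and C2–C3 lies inside a 1,3-dicarbonyl unit (Claisen retron). The cut leaves C1 and C2 in malonate 11 and C3 to C6 in enone 10, with the whole ring A ester already on the C6 arm, so the benzylic oxygen is acylated before ring B exists and is never free. Forward, one alkoxide-mediated operation has to add 11 to 10, pass through adduct 12 and close the ring without touching the ring A ester.

10 to 8 and 9. The C=C bond of 10 (future C5–C6) is cut by cross-metathesis. Vinyl ketone 9 brings C3, C4, C5 and the C3 methyl; allyl ester 8 brings C6 and the CH2O arm. The forward reaction must give the E-enone and tolerate the acetal.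

8 to 5 and 6. The C1'–C(=O) bond is cut. Aryllithium 7, made from 5 by directed metalation, is acylated by chloroformate 6, which installs the carboxyl carbon and the allyl ester in one step. The only ring hydrogens of 5 are the two equivalent ones ortho to an ether, so the site is fixed by the substrate.

5 to 4 to 2 to 1. Acetal 5 comes from aldehyde 4. The C3'–CHO bond of 4 is cut to aryllithium 3, generated from the symmetric bis-ether 2 at the unique carbon flanked by both ethers, so the formyl position is unambiguous. 2 is the double ether of orcinol 1, which already holds the C6' methyl and both ring A oxygens.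

## Alternatives that were turned down

Alternative 1: Aryne route to the C3' aldehyde and C4' phenol.
- **Disconnection:** the C3'–CHO and C4'–O bonds of ring A, removed together at the end.
- **Forward key step:** a fluoride source unmasks the C3'–C4' aryne from the ortho-silyl aryl triflate A2. The carbonyl oxygen of the formamide A3 adds to C4', the aryne carbon remote from the C2' ether. The aryl anion at C3' closes on the iminium carbon, and the strained benzoxete opens and is hydrolysed to salicylaldehyde A1.
- **For:** two bonds form in one mild step, the CHO/OH pair comes out in the right orientation, no acetal is needed and ring B undergoes no redox change. On mildness of the end game it is stronger than the chosen route, which needs a hot alkoxide step and a dehydrogenation.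
- **Against:** A2 must carry silicon on the most crowded carbon and a triflate on C4'. The C4' oxygen, which 1 already has, is spent as a leaving group and then bought back, whereas step 2 formylates the same carbon directly. The phenoxide freed in A1 can itself trap the aryne, and three methoxymethyl groups remain to be removed.
- **Comparison:** the alternative does not address ring B at all. A2 presupposes the ring B benzyl alcohol next to its methyl ester, the arrangement that lactonises, and the five contiguous substituents of ring B still have to be made. The chosen strategy spends its key step on that ring and takes ring A from 1 in four conventional steps.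

Alternative 2: De novo ring A by a ketene benzannulation.
- **Disconnection:** C2'–C3', C4'–C5' and C1'–C2' of ring A.
- **Forward key step:** irradiation of diazo ketone A5 gives, by Wolff rearrangement, a vinylketene. The unsubstituted carbon of ynol ether A6 bonds to the ketene carbonyl carbon in a [2+2] addition, and 4-pi opening, 6-pi closure and tautomerisation deliver phenol A4 with C2'–OH free and C4' as its tert-butyl ether.
- **For:** regiochemistry follows from ketene and ynol ether polarity, and the two ring A oxygens emerge differentiated, so a later ortho-formylation can be steered to C3' by the free phenol. On telling the two phenols apart it is stronger than the chosen route.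
- **What the chosen route offers instead:** it needs no differentiation, because in 2 the carbon between the two ethers is unique by symmetry.
- **Against:** A4 still lacks the formyl carbon, so another C–C bond formation on a ring with a second open position (C5') and three deprotections follow. A5 needs diazo ketone chemistry on a dienoate and a photochemical step beside the light-absorbing ring B ester. A6 is volatile and acid-labile.
- **Comparison:** the ring it constructs has the substitution pattern of 1, which is commercially available, while ring B is again presupposed with its lactonisation-prone benzyl alcohol. It is longer by several steps.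

Alternative 3: Ring B by cycloaddition to a tethered ynoate.
- **Disconnection:** C1–C2 and C5–C6 of ring B.
- **Forward key step:** diene A9 adds thermally across the triple bond of ynoate A8. The nucleophilic CH2 terminus (C5) bonds to the beta carbon of the ynoate (C6) and the ketene acetal terminus (C2) to C1. The adduct aromatises by extrusion of a silyl methyl ether and desilylation to A7.
- **For:** it is convergent, reaches the aromatic oxidation level directly, creates no stereocentre and uses no alkoxide. The ring A ester is on the C6 arm before ring B exists, as in the chosen route. It is probably one step shorter. On oxidation-state economy and step count it is as strong or stronger.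
- **Against:** the ketene acetal terminus of A9 is fully substituted and the next carbon bears a methyl, so one substituent must point inward in the s-cis conformer and the cycloaddition is slowed. A8 is only a singly activated internal alkyne, so forcing temperatures are needed, at which silyl dienol ethers migrate and hydrolyse. A8 carries the free aldehyde, an electrophile for a silyl ketene acetal, and its propargylic aroate can isomerise or be displaced.
- **Comparison:** the chosen route pays one extra oxidation step and in return uses two stable partners (10 and 11) under ionic conditions that are known to accept the C3 methyl, with the aldehyde masked.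

Key step: step 6

Remark on the chemistry: 12 and 13 are racemic (one enantiomer is drawn) and their stereocentres are erased in step 7. Orcinol is assumed to be used in anhydrous form.

## Steps

Step 1
Reactants: 1 orcinol (5-methylbenzene-1,3-diol)
Product: 2 1,3-bis(methoxymethoxy)-5-methylbenzene
Conditions: NaH (2.4 equiv), MOMCl (2.4 equiv), DMF, 0 °C to rt
Reagents that add atoms: chloromethyl methyl ether, COCCl
Why: Double Williamson etherification of the bis-phenoxide with the reactive alpha-chloro ether; the methoxymethyl groups direct the later lithiations and are stable to organolithiums, alkoxide and metathesis.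

Step 2
Reactants: 2 1,3-bis(methoxymethoxy)-5-methylbenzene
Product: 4 2,6-bis(methoxymethoxy)-4-methylbenzaldehyde, via 2,6-bis(methoxymethoxy)-4-methylphenyllithium 3 (not isolated)
Conditions: n-BuLi (1.1 equiv), TMEDA, THF, 0 °C; DMF, 0 °C to rt; H2O
Reagents that add atoms: N,N-dimethylformamide, CN(C)C=O
Why: Directed ortho-metalation; the carbon between the two methoxymethoxy groups is activated by both and is the unique doubly flanked site of the symmetric arene, and the aryllithium is formylated by the formamide.

Step 3
Reactants: 4 2,6-bis(methoxymethoxy)-4-methylbenzaldehyde
Product: 5 2-(dimethoxymethyl)-1,3-bis(methoxymethoxy)-5-methylbenzene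
Conditions: HC(OMe)3 (5 equiv), PPTS (5 mol%), MeOH, rt; Et3N quench
Reagents that add atoms: trimethyl orthoformate, COC(OC)OC; methanol, CO
Why: Acid-catalysed acetalisation driven by the orthoformate as water scavenger; the weak pyridinium acid at room temperature should leave the aryl methoxymethyl ethers intact, and the acetal removes the one electrophile on ring A that malonate could attack in step 6.

Step 4
Reactants: 5 2-(dimethoxymethyl)-1,3-bis(methoxymethoxy)-5-methylbenzene; 6 allyl chloroformate
Product: 8 allyl 3-(dimethoxymethyl)-2,4-bis(methoxymethoxy)-6-methylbenzoate, via 3-(dimethoxymethyl)-2,4-bis(methoxymethoxy)-6-methylphenyllithium 7 (not isolated)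
Conditions: s-BuLi (1.2 equiv), TMEDA, THF, −78 °C; cannulation into 6 (2 equiv), THF, −78 °C to rt
Reagents that add atoms: none
Why: Second directed ortho-metalation: the two remaining ring hydrogens are equivalent and ortho to a methoxymethoxy group, while the methyl is meta to both ethers and gets no lateral assistance; inverse addition of the hindered aryllithium to excess chloroformate (acyl substitution) should stop at the ester, because the 2,6-disubstituted product resists a second addition.

Step 5
Reactants: 8 allyl 3-(dimethoxymethyl)-2,4-bis(methoxymethoxy)-6-methylbenzoate; 9 pent-1-en-3-one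
Product: 10 (E)-4-oxohex-2-enyl 3-(dimethoxymethyl)-2,4-bis(methoxymethoxy)-6-methylbenzoate
Conditions: second-generation Grubbs catalyst RuCl2(=CHPh)(PCy3)(H2IMes) (3 mol%), 9 (3 equiv), CH2Cl2, 40 °C
Reagents that add atoms: none
Why: Olefin cross-metathesis between a terminal allylic ester and an electron-poor vinyl ketone used in excess; the enone partner homodimerises slowly, so the cross product should dominate, and the conjugated disubstituted alkene forms as the E isomer under thermodynamic control.

Step 6
Reactants: 10 (E)-4-oxohex-2-enyl 3-(dimethoxymethyl)-2,4-bis(methoxymethoxy)-6-methylbenzoate; 11 dimethyl malonate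
Product: 13 methyl trans-6-({[3-(dimethoxymethyl)-2,4-bis(methoxymethoxy)-6-methylbenzoyl]oxy}methyl)-2-hydroxy-3-methyl-4-oxocyclohex-2-ene-1-carboxylate (racemic), via malonate Michael adduct 12 (not isolated)
Conditions: 11 (1.5 equiv), NaOMe (1.3 equiv), MeOH, 0 °C to rt, then reflux; AcOH to pH 6, 0 °C
Reagents that add atoms: none
Why: Sodiomalonate adds in a conjugate sense to the beta carbon of 10 and forms C1–C6, giving 12 as its ketone enolate. Proton exchange moves the enolate to the ethyl side, and that carbon (C3) attacks one malonate ester carbonyl (C2), expels methoxide and forms C2–C3; deprotonation of the product to its vinylogous carboxylate pulls every equilibrium forward. The closest known reaction is the Michael-Claisen annulation of dimethyl malonate with hex-4-en-3-one, the classical entry to the 3,6-dimethyl dihydroresorcylate. The ring closes in the 6-exo-trig mode; the only other closure, from C5, would give a four-membered ring. C6 is set in the conjugate addition without control and is racemic; C1 is the alpha carbon of a beta-keto ester, epimerises under the conditions and should settle trans to the C6 arm. The step needs chemoselectivity for the malonate ester over the ring A ester, which the substrate secures: attack of C3 on the aroate would need a seven-membered transition state, and the aroate is 2,6-disubstituted and shielded from methoxide. The aldehyde is masked, so no Knoevenagel condensation can compete, and malonate in excess over NaOMe keeps free methoxide low, which limits gamma-deprotonation of the enone and ester methanolysis.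

Step 7
Reactants: 13 methyl trans-6-({[3-(dimethoxymethyl)-2,4-bis(methoxymethoxy)-6-methylbenzoyl]oxy}methyl)-2-hydroxy-3-methyl-4-oxocyclohex-2-ene-1-carboxylate
Product: 14 methyl 6-({[3-(dimethoxymethyl)-2,4-bis(methoxymethoxy)-6-methylbenzoyl]oxy}methyl)-2,4-dihydroxy-3-methylbenzoate
Conditions: DDQ (1.1 equiv), 1,4-dioxane, 60 °C
Reagents that add atoms: none
Why: Quinone dehydrogenation of an enolised cyclohexane-1,3-dione to the resorcinol: hydride is taken from C6, which is allylic to the enol double bond, the acidic C1 proton is lost and the dienone tautomerises, aromaticity making the process irreversible. The acetal C–H of ring A is held in the ring plane by its two ortho ethers and is poorly aligned for hydride loss; both stereocentres disappear.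

Step 8
Reactants: 14 methyl 6-({[3-(dimethoxymethyl)-2,4-bis(methoxymethoxy)-6-methylbenzoyl]oxy}methyl)-2,4-dihydroxy-3-methylbenzoate
Product: 15 methyl 6-{[(3-formyl-2,4-dihydroxy-6-methylbenzoyl)oxy]methyl}-2,4-dihydroxy-3-methylbenzoate
Conditions: HCl (2 M aq), THF, 40 °C
Reagents that add atoms: water, O
Why: Acid hydrolysis of three acetals (the dimethyl acetal and two methoxymethyl ethers). Both aryl esters are 2,6-disubstituted and resist acid hydrolysis, and the benzylic C–O bond is meta to both ring B hydroxyls and ortho to the ester, so it should not ionise.

## Compound list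

1 | orcinol (5-methylbenzene-1,3-diol) | Cc1cc(O)cc(O)c1 | starting material
2 | 1,3-bis(methoxymethoxy)-5-methylbenzene | COCOc1cc(C)cc(OCOC)c1 | intermediate
3 | 2,6-bis(methoxymethoxy)-4-methylphenyllithium | [Li]c1c(OCOC)cc(C)cc1OCOC | intermediate (not isolated)
4 | 2,6-bis(methoxymethoxy)-4-methylbenzaldehyde | COCOc1cc(C)cc(OCOC)c1C=O | intermediate
5 | 2-(dimethoxymethyl)-1,3-bis(methoxymethoxy)-5-methylbenzene | COCOc1cc(C)cc(OCOC)c1C(OC)OC | intermediate
6 | allyl chloroformate (prop-2-enyl carbonochloridate) | C=CCOC(=O)Cl | starting material
7 | 3-(dimethoxymethyl)-2,4-bis(methoxymethoxy)-6-methylphenyllithium | [Li]c1c(C)cc(OCOC)c(C(OC)OC)c1OCOC | intermediate (not isolated)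
8 | allyl 3-(dimethoxymethyl)-2,4-bis(methoxymethoxy)-6-methylbenzoate | C=CCOC(=O)c1c(C)cc(OCOC)c(C(OC)OC)c1OCOC | intermediate
9 | pent-1-en-3-one | CCC(=O)C=C | starting material
10 | (E)-4-oxohex-2-enyl 3-(dimethoxymethyl)-2,4-bis(methoxymethoxy)-6-methylbenzoate | CCC(=O)/C=C/COC(=O)c1c(C)cc(OCOC)c(C(OC)OC)c1OCOC | intermediate
11 | dimethyl malonate | COC(=O)CC(=O)OC | starting material
12 | dimethyl 2-(1-{[3-(dimethoxymethyl)-2,4-bis(methoxymethoxy)-6-methylbenzoyl]oxy}-4-oxohexan-2-yl)propanedioate (racemic, one enantiomer drawn) | COC(=O)C(C(=O)OC)[C@@H](COC(=O)c1c(C)cc(OCOC)c(C(OC)OC)c1OCOC)CC(=O)CC | intermediate (not isolated)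
13 | methyl trans-6-({[3-(dimethoxymethyl)-2,4-bis(methoxymethoxy)-6-methylbenzoyl]oxy}methyl)-2-hydroxy-3-methyl-4-oxocyclohex-2-ene-1-carboxylate (racemic, one enantiomer drawn) | COC(=O)[C@@H]1[C@@H](COC(=O)c2c(C)cc(OCOC)c(C(OC)OC)c2OCOC)CC(=O)C(C)=C1O | intermediate
14 | methyl 6-({[3-(dimethoxymethyl)-2,4-bis(methoxymethoxy)-6-methylbenzoyl]oxy}methyl)-2,4-dihydroxy-3-methylbenzoate | COC(=O)c1c(COC(=O)c2c(C)cc(OCOC)c(C(OC)OC)c2OCOC)cc(O)c(C)c1O | intermediate
15 | methyl 6-{[(3-formyl-2,4-dihydroxy-6-methylbenzoyl)oxy]methyl}-2,4-dihydroxy-3-methylbenzoate | COC(=O)c1c(COC(=O)c2c(C)cc(O)c(C=O)c2O)cc(O)c(C)c1O | target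

## Step count and least certain steps

Total: 8 steps. Longest linear sequence: 8 steps (1 to 15); compounds 6, 9 and 11 are commercially available and enter directly.

Step 6 (key step).
- **What may go wrong:** gamma-deprotonation of the enone by alkoxide, followed by reprotonation to the enol-ester isomer and loss of the aroate; slow methanolysis of the benzylic aroate at reflux; reversal of the conjugate addition before ring closure. The product is also about as acidic as a carboxylic acid and may strip its own acetal on standing. That loss is tolerated, since the aldehyde is unmasked in step 8 anyway.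
- **Fallback:** reach 13 from a less acidic acceptor and a softer nucleophile. From 8, cross-metathesis with methyl acrylate under the catalyst of step 5 should give (E)-4-methoxy-4-oxobut-2-enyl 3-(dimethoxymethyl)-2,4-bis(methoxymethoxy)-6-methylbenzoate F1. Methyl 3-oxopentanoate and NaOMe in MeOH then add through the carbon between the two carbonyls to give dimethyl 3-({[3-(dimethoxymethyl)-2,4-bis(methoxymethoxy)-6-methylbenzoyl]oxy}methyl)-2-propanoylpentanedioate F2, which is not isolated. Its ethyl ketone carbon closes onto the terminal ester (C3–C4 instead of C2–C3) and the route is rejoined at 13.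

Step 7.
- **What may go wrong:** sluggish hydride transfer from C6, which is deactivated by the neighbouring acyloxymethyl group; oxidation at the acetal C–H or over-oxidation of the freshly formed methylresorcinol; acetal cleavage by the acidic hydroquinone.
- **Fallback:** replace oxidation by an elimination. From 13, LiN(i-Pr)2 (2.2 equiv) in THF at −78 °C forms the dianion, which PhSeBr should selenenylate at C1, its most basic carbon, anti to the C6 arm, giving methyl 6-({[3-(dimethoxymethyl)-2,4-bis(methoxymethoxy)-6-methylbenzoyl]oxy}methyl)-2-hydroxy-3-methyl-4-oxo-1-(phenylselanyl)cyclohex-2-ene-1-carboxylate F3. H2O2 and pyridine in CH2Cl2 at 0 °C give the corresponding selenoxide F4, which is not isolated. Syn-elimination toward the cis C6–H and tautomerisation rejoin the route at 14.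

Step 4.
- **What may go wrong:** slow or unselective metalation at the crowded position, with competing deprotonation of the ring methyl or attack of the base on the acetal.
- **Fallback:** fix the site by halogen. From 5, NBS in MeCN at 0 °C should brominate the only free ring position, which is ortho and para to the two ethers, to give 1-bromo-3-(dimethoxymethyl)-2,4-bis(methoxymethoxy)-6-methylbenzene F5. Bromine-lithium exchange with n-BuLi in THF at −78 °C gives 7, where the route is rejoined before the addition to 6.

Step 5.
- **What may go wrong:** homodimerisation of 8, migration of the double bond to the enol ester through ruthenium hydride species, and polymerisation of 9.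
- **Fallback:** build the enone by olefination. From 8, OsO4 (cat.), NaIO4 and 2,6-lutidine in dioxane/H2O cleave the alkene to 2-oxoethyl 3-(dimethoxymethyl)-2,4-bis(methoxymethoxy)-6-methylbenzoate F6. Wittig reaction with the stabilised ylide Ph3P=CHC(O)Et in CH2Cl2 at rt should give the E-enone and rejoin the route at 10.

Step 8.
- **What may go wrong:** electrophilic substitution of ring B at C5 (ortho and para to its two hydroxyls) by the formaldehyde set free, or incomplete removal of the hindered C2' ether under conditions mild enough for the esters.
- **Fallback:** change the order so that deprotection takes place while ring B is not yet an arene. From 13, HCl (2 M aq) in THF gives methyl trans-6-{[(3-formyl-2,4-dihydroxy-6-methylbenzoyl)oxy]methyl}-2-hydroxy-3-methyl-4-oxocyclohex-2-ene-1-carboxylate F7. DDQ in dioxane then dehydrogenates the dione and rejoins the route at 15.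

## Further compounds

F1 | step 6 | (E)-4-methoxy-4-oxobut-2-enyl 3-(dimethoxymethyl)-2,4-bis(methoxymethoxy)-6-methylbenzoate | COC(=O)/C=C/COC(=O)c1c(C)cc(OCOC)c(C(OC)OC)c1OCOC
F2 | step 6 | dimethyl 3-({[3-(dimethoxymethyl)-2,4-bis(methoxymethoxy)-6-methylbenzoyl]oxy}methyl)-2-propanoylpentanedioate (racemic mixture of diastereomers, not isolated) | CCC(=O)C(C(=O)OC)C(COC(=O)c1c(C)cc(OCOC)c(C(OC)OC)c1OCOC)CC(=O)OC
F3 | step 7 | methyl 6-({[3-(dimethoxymethyl)-2,4-bis(methoxymethoxy)-6-methylbenzoyl]oxy}methyl)-2-hydroxy-3-methyl-4-oxo-1-(phenylselanyl)cyclohex-2-ene-1-carboxylate (racemic, selanyl group trans to the C6 arm) | COC(=O)[C@@]1([Se]c2ccccc2)[C@@H](COC(=O)c2c(C)cc(OCOC)c(C(OC)OC)c2OCOC)CC(=O)C(C)=C1O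
F4 | step 7 | selenoxide of F3 (racemic, configuration at selenium undefined, not isolated) | COC(=O)[C@@]1([Se](=O)c2ccccc2)[C@@H](COC(=O)c2c(C)cc(OCOC)c(C(OC)OC)c2OCOC)CC(=O)C(C)=C1O
F5 | step 4 | 1-bromo-3-(dimethoxymethyl)-2,4-bis(methoxymethoxy)-6-methylbenzene | Brc1c(C)cc(OCOC)c(C(OC)OC)c1OCOC
F6 | step 5 | 2-oxoethyl 3-(dimethoxymethyl)-2,4-bis(methoxymethoxy)-6-methylbenzoate | O=CCOC(=O)c1c(C)cc(OCOC)c(C(OC)OC)c1OCOC
F7 | step 8 | methyl trans-6-{[(3-formyl-2,4-dihydroxy-6-methylbenzoyl)oxy]methyl}-2-hydroxy-3-methyl-4-oxocyclohex-2-ene-1-carboxylate (racemic, one enantiomer drawn) | COC(=O)[C@@H]1[C@@H](COC(=O)c2c(C)cc(O)c(C=O)c2O)CC(=O)C(C)=C1O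
A1 | alternative 1 | [2-(methoxycarbonyl)-3,5-bis(methoxymethoxy)-4-methylphenyl]methyl 3-formyl-4-hydroxy-2-(methoxymethoxy)-6-methylbenzoate | COC(=O)c1c(COC(=O)c2c(C)cc(O)c(C=O)c2OCOC)cc(OCOC)c(C)c1OCOC
A2 | alternative 1 | [2-(methoxycarbonyl)-3,5-bis(methoxymethoxy)-4-methylphenyl]methyl 2-(methoxymethoxy)-6-methyl-4-[(trifluoromethanesulfonyl)oxy]-3-(trimethylsilyl)benzoate | COC(=O)c1c(COC(=O)c2c(C)cc(OS(=O)(=O)C(F)(F)F)c([Si](C)(C)C)c2OCOC)cc(OCOC)c(C)c1OCOC
A3 | alternative 1 | N,N-dimethylformamide | CN(C)C=O
A4 | alternative 2 | [2-(methoxycarbonyl)-3,5-bis(methoxymethoxy)-4-methylphenyl]methyl 4-tert-butoxy-2-hydroxy-6-methylbenzoate | COC(=O)c1c(COC(=O)c2c(C)cc(OC(C)(C)C)cc2O)cc(OCOC)c(C)c1OCOC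
A5 | alternative 2 | [2-(methoxycarbonyl)-3,5-bis(methoxymethoxy)-4-methylphenyl]methyl (E)-5-diazo-3-methyl-4-oxopent-2-enoate | COC(=O)c1c(COC(=O)/C=C(\C)C(=O)C=[N+]=[N-])cc(OCOC)c(C)c1OCOC
A6 | alternative 2 | tert-butoxyethyne | CC(C)(C)OC#C
A7 | alternative 3 | [3,5-dihydroxy-2-(methoxycarbonyl)-4-methylphenyl]methyl 3-formyl-2,4-bis(methoxymethoxy)-6-methylbenzoate | COC(=O)c1c(COC(=O)c2c(C)cc(OCOC)c(C=O)c2OCOC)cc(O)c(C)c1O
A8 | alternative 3 | 4-methoxy-4-oxobut-2-ynyl 3-formyl-2,4-bis(methoxymethoxy)-6-methylbenzoate | COC(=O)C#CCOC(=O)c1c(C)cc(OCOC)c(C=O)c1OCOC
A9 | alternative 3 | 1-methoxy-2-methyl-1,3-bis(trimethylsilyloxy)buta-1,3-diene (geometry at the ketene acetal double bond unspecified) | COC(O[Si](C)(C)C)=C(C)C(=C)O[Si](C)(C)C
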